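# Synthesis proposal for CNP0144156.0: 5,7-dihydroxy-6-methoxy-3-(2,3,4-trimethoxyphenyl)-4H-chromen-4-one (17)

## The problem

The target 17 is a flat isoflavone without stereocentres, so every difficulty is one of position. Ring A is a pentasubstituted benzene whose single methyl ether (C6) lies between two free hydroxyls (C5, C7), with the only hydrogen at C8. The 8-methoxy isomer carries the same groups and arises whenever ring C is closed onto a ring A with two free ortho oxygens, or when a chromone with free O5 is opened and reclosed. The two phenols must be set free at the end beside four methyl ethers, so late demethylation is excluded and a second kind of protecting group is needed from the start. The C3–C1' bond joins ring C to a ring B with a methoxy group ortho to the junction, which makes a late cross-coupling hindered and prone to protodeboronation. Ring C is sensitive: C2 is an electrophilic vinylogous ester carbon that hydroxide can open with loss of C2, and both benzene rings are easily oxidised. The feature that the plan uses is that the ring-fusion carbons C4a and C8a of ring A are neighbours and carry C4(=O) and O1, which together are the atoms of one carboxylate group. C2 is bonded to O1 at the oxidation level of a formate, and C5 beside C4a bears oxygen while C8 beside C8a bears hydrogen, which is the pattern of a 3-alkoxybenzyne whose polarisation tells the two ends of the carboxylate where to add.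

## Retrosynthesis

**17 from 16.** The two O–CH2OCH3 bonds at O5 and O7 are cut. Methoxymethyl ethers are chosen because they survive organolithium, fluoride at high temperature and hydroxide, and are removed by acid methanolysis that leaves the four methyl ethers alone. With O5 masked until the last step, only one phenolic oxygen can ever close ring C, so the 6-methoxy and 8-methoxy patterns cannot interconvert.

**16 from aryne 14 and acid 13 (key disconnection).** Three bonds are cut at once: C8a–O1, C4a–C4 and O1–C2. All of ring C except the two fusion carbons, including the C4 carbonyl oxygen and the ring B substituent, then comes from the α-aryl-β-methoxyacrylic acid 13, and ring A comes from the aryne 14. Cutting only C4a–C4 (aromatic acylation) leaves the choice of ortho oxygen to ring A. Cutting C3–C1' keeps the whole chromone to be built first. The chosen cut makes the regiochemistry a consequence of aryne polarisation. The forward reaction must deliver the carboxylate oxygen to the aryne carbon remote from the flanking oxygen substituent, transfer the acyl group to the neighbouring carbon faster than the aryl carbanion is protonated, and close ring C by phenolate addition to the β-carbon with loss of methoxide through 15.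

**14 from 8, and 8 from 5 and 4.** The aryne is unmasked by fluoride from the ortho-silylaryl triflate 8. Compound 8 comes from bromophenol 5 by silyl ether formation (6), bromine–lithium exchange and O→C silyl shift to the phenolate 7, then triflation. Phenol 4 has a mirror plane through C1 and C4, so its two ortho positions are identical and bromination can give only one monobromide 5.

**4 from 2 and 1.** The C–O bond at the future C8a is cut. In the bis-ether 2 the required position is the only ring C–H without an ortho substituent, so a sterically governed C–H borylation (3) followed by oxidation places the hydroxyl there. Electrophilic substitution or directed lithiation would go next to an ether oxygen instead. Compound 2 comes in one step from 2-methoxyresorcinol 1, which already holds the oxygen–methoxy–oxygen pattern of C5 to C7.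

**13 from 12, 10 and 9.** The C2–C3 bond is cut: C2 is brought in as a formate carbon by formylation of ester 10 and O-methylation of the enolate 11 to 12, and saponification gives 13. The hindered C3–C1' bond is never made, because it is the benzylic C–C bond of the purchased acid 9.

## Roads not taken

**Alternative 1:** the deoxybenzoin route, the most obvious one. The cut is C4a–C4 plus the C2 unit. Lewis-acid acylation of 2-methoxybenzene-1,3,5-triol A1 with acid 9 would give the deoxybenzoin A2, and a one-carbon formylative ring closure would give the chromone. A2 has two different free ortho hydroxyls, so closure can give 17 or its 8-methoxy isomer A3, and nothing in A2 decides between them. The Lewis-acid conditions also allow opening and reclosure. The chosen plan fixes this point by the polarity of aryne 14 and by the mask on O5.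

**Alternative 2:** cut C3–C1'. A Suzuki–Miyaura coupling of the 3-iodochromone A5 with the boronic acid A6 under Pd(PPh3)4 (zerovalent palladium) would form the bond. A5 has to be made from the selectively protected acetophenone A4, whose preparation from a trihydroxy-methoxy-acetophenone meets the same 6/8 ambiguity at the protection stage. Ring C is then built in two further operations before the coupling. A6 is ortho-substituted and electron-rich, so protodeboronation competes. The chosen plan is shorter and never has to form this bond.

**Alternative 3:** oxidative 1,2-aryl shift of a chalcone. Condensation of A4 with 2,3,4-trimethoxybenzaldehyde A7 would give chalcone A8. An oxidant such as Tl(NO3)3 (trivalent thallium) or PhI(OAc)2 in methanol would move ring B from the β- to the α-carbon to give acetal A9, and acid would close ring C. The route again needs A4, and the electron-rich ring A with a free phenol competes for the oxidant. The acid closure removes the acetal ether on the second ortho oxygen at the same time, so both ortho oxygens can close and A3 can form. The chosen plan needs no oxidant on an electron-rich arene and no acid while ring C is being formed.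

Key step: step 8

Assumption: 1 and 9 are taken as purchasable; the target has no stereocentre, and the double-bond geometry of 12 and 13 is erased in step 8.

## Route

Step 1
Reactants: 1 2-methoxyresorcinol (2-methoxybenzene-1,3-diol)
Product: 2 2-methoxy-1,3-bis(methoxymethoxy)benzene
Conditions: NaH, MOMCl, DMF, 0 °C → rt
Reagents that add atoms: chloromethyl methyl ether (MOMCl), COCCl
Why: Double Williamson O-alkylation of the two equivalent phenoxides; the methyl ether between them is untouched, and the acetal ethers later tolerate organolithium, fluoride and hydroxide.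

Step 2
Reactants: 2 2-methoxy-1,3-bis(methoxymethoxy)benzene
Product: 4 4-methoxy-3,5-bis(methoxymethoxy)phenol, via aryl pinacol boronate 3 (not isolated)
Conditions: [Ir(OMe)(cod)]2 (cat.), 4,4'-di-tert-butyl-2,2'-bipyridine (cat.), B2pin2, THF, 80 °C; then aq. H2O2, NaOH, 0 °C → rt
Reagents that add atoms: hydrogen peroxide, OO (the phenol oxygen of 4); bis(pinacolato)diboron, CC1(C)OB(OC1(C)C)B1OC(C)(C)C(C)(C)O1 (the boryl group of 3 only)
Why: Iridium-catalysed aromatic C–H borylation is governed by sterics and takes C5 of 2, the only ring C–H without an ortho substituent; oxidation of boronate 3 in the same flask (boron-to-oxygen 1,2-shift) puts the hydroxyl at that carbon and gives the symmetric phenol 4.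

Step 3
Reactants: 4 4-methoxy-3,5-bis(methoxymethoxy)phenol
Product: 5 2-bromo-4-methoxy-3,5-bis(methoxymethoxy)phenol
Conditions: NBS (1.0 equiv), CH2Cl2, −78 → 0 °C
Reagents that add atoms: N-bromosuccinimide, O=C1CCC(=O)N1Br
Why: Electrophilic aromatic bromination ortho to the free hydroxyl (the para position is blocked by the methoxy group); the two ortho positions of 4 are related by the mirror plane through C1 and C4, so one equivalent at low temperature should give a single monobromide.

Step 4
Reactants: 5 2-bromo-4-methoxy-3,5-bis(methoxymethoxy)phenol
Product: 8 4-methoxy-3,5-bis(methoxymethoxy)-2-(trimethylsilyl)phenyl trifluoromethanesulfonate, via aryl trimethylsilyl ether 6 (not isolated), via lithium ortho-silylphenolate 7 (not isolated)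
Conditions: HMDS, THF, 65 °C, then evaporation; n-BuLi, THF, −78 °C; PhNTf2, −78 °C → rt
Reagents that add atoms: hexamethyldisilazane, C[Si](C)(C)N[Si](C)(C)C; N-phenylbis(trifluoromethanesulfonimide), O=S(=O)(N(c1ccccc1)S(=O)(=O)C(F)(F)F)C(F)(F)F
Why: O-Silylation, bromine–lithium exchange and anionic 1,3 O→C silyl shift (retro-Brook rearrangement) place the silyl group on the carbon that bore bromine, and phenolate 7 is trapped as the triflate; this is the standard one-flask route from ortho-bromophenols to ortho-silylaryl triflates, with PhNTf2 chosen over the anhydride to spare the acetal ethers.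

Step 5
Reactants: 9 2-(2,3,4-trimethoxyphenyl)acetic acid
Product: 10 methyl 2-(2,3,4-trimethoxyphenyl)acetate
Conditions: MeOH, H2SO4 (cat.), reflux
Reagents that add atoms: methanol, CO
Why: Fischer esterification; it masks the acid so that the benzylic position can be formylated.

Step 6
Reactants: 10 methyl 2-(2,3,4-trimethoxyphenyl)acetate
Product: 12 methyl (E)-3-methoxy-2-(2,3,4-trimethoxyphenyl)acrylate, via sodium formyl enolate 11 (not isolated)
Conditions: NaH, HCO2Me, DMF, 0 °C → rt; then Me2SO4, rt
Reagents that add atoms: methyl formate, COC=O; dimethyl sulfate, COS(=O)(=O)OC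
Why: Crossed Claisen condensation with methyl formate gives formyl enolate 11, which the hard electrophile methylates on oxygen to the thermodynamically preferred (E)-β-methoxyacrylate, as in strobilurin-type side chains; C2 of the target is thereby installed at the formate level with a leaving group.

Step 7
Reactants: 12 methyl (E)-3-methoxy-2-(2,3,4-trimethoxyphenyl)acrylate
Product: 13 (E)-3-methoxy-2-(2,3,4-trimethoxyphenyl)acrylic acid
Conditions: LiOH·H2O, THF/MeOH/H2O, rt; then 1 M HCl, 0 °C (pH 3)
Reagents that add atoms: lithium hydroxide, [Li+].[OH-]
Why: Saponification (BAc2) of the methyl ester; the β-methoxyacrylate is a vinylogous carbonate and a poor Michael acceptor, so ester hydrolysis should precede attack at the β-carbon, and cold, mild acidification should spare the enol ether.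

Step 8
Reactants: 8 4-methoxy-3,5-bis(methoxymethoxy)-2-(trimethylsilyl)phenyl trifluoromethanesulfonate (1.5 equiv); 13 (E)-3-methoxy-2-(2,3,4-trimethoxyphenyl)acrylic acid
Product: 16 6-methoxy-5,7-bis(methoxymethoxy)-3-(2,3,4-trimethoxyphenyl)-4H-chromen-4-one, via aryne 14 (not isolated), via cesium ortho-acylphenolate 15 (not isolated)
Conditions: CsF (4 equiv), THF, 125 °C, sealed tube
Reagents that add atoms: none
Why: Proposed new method: fluoride removes the silyl group of 8 and triflate leaves to give aryne 14; the carboxylate of 13 adds through oxygen to the aryne carbon remote from the flanking methoxymethoxy group, and the aryl carbanion formed next to that group attacks the ester carbonyl (4-exo-trig) to a benzoxete alkoxide that opens to the ortho-acylphenolate 15, a net insertion of the aryne into the C(=O)–O bond. The phenolate oxygen of 15 then adds 6-endo-trig to the β-carbon of the β-methoxy enone and methoxide leaves (E1cB), which closes ring C as the pyranone of 16. The closest known reaction type is the fluoride-induced insertion of arynes into the C–O bond of carboxylic acids to give ortho-hydroxyaryl ketones, which with α,β-unsaturated acids runs on to 4-chromanones and with arylpropiolic acids to flavones by oxa-Michael closure in the same flask; new here is a β-alkoxyacrylic acid, whose leaving group turns that closure into an addition–elimination and gives a 3-arylchromone directly. The step needs oxygen on the future C8a and acyl on the future C4a. This is secured by the C–O bond beside the triple bond, whose inductive pull distorts the aryne so that the remote carbon is the more electrophilic and the carbanion develops next to oxygen, as in 3-methoxybenzyne. Acyl transfer must beat protonation of the carbanion and its 6-endo attack on the β-carbon (which would give a coumarin); the aprotic medium and high temperature favour transfer, and the s-cis aryl ester holds the carbonyl carbon, not the β-carbon, within reach of the in-plane carbanion orbital. No stereocentre is formed, and the geometry of 13 is lost because the Cα–Cβ bond is single before methoxide leaves. Because O5 is masked, only one phenolate can close, so no 8-methoxy isomer can form.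

Step 9
Reactants: 16 6-methoxy-5,7-bis(methoxymethoxy)-3-(2,3,4-trimethoxyphenyl)-4H-chromen-4-one
Product: 17 5,7-dihydroxy-6-methoxy-3-(2,3,4-trimethoxyphenyl)-4H-chromen-4-one (target)
Conditions: HCl, MeOH, 50 °C
Reagents that add atoms: none
Why: Acid-catalysed transacetalisation of the two methoxymethyl ethers to methanol; aryl methyl ethers and the chromone are inert under these conditions, and ring C is not opened in acid, so the 6-methoxy pattern is kept.

## Compound list

1 | 2-methoxyresorcinol (2-methoxybenzene-1,3-diol) | COc1c(O)cccc1O | starting material
2 | 2-methoxy-1,3-bis(methoxymethoxy)benzene | COCOc1cccc(OCOC)c1OC | intermediate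
3 | 2-[4-methoxy-3,5-bis(methoxymethoxy)phenyl]-4,4,5,5-tetramethyl-1,3,2-dioxaborolane | COCOc1cc(B2OC(C)(C)C(C)(C)O2)cc(OCOC)c1OC | intermediate (not isolated)
4 | 4-methoxy-3,5-bis(methoxymethoxy)phenol | COCOc1cc(O)cc(OCOC)c1OC | intermediate
5 | 2-bromo-4-methoxy-3,5-bis(methoxymethoxy)phenol | COCOc1cc(O)c(Br)c(OCOC)c1OC | intermediate
6 | [2-bromo-4-methoxy-3,5-bis(methoxymethoxy)phenoxy]trimethylsilane | COCOc1cc(O[Si](C)(C)C)c(Br)c(OCOC)c1OC | intermediate (not isolated)
7 | lithium 4-methoxy-3,5-bis(methoxymethoxy)-2-(trimethylsilyl)phenolate | [Li+].[O-]c1cc(OCOC)c(OC)c(OCOC)c1[Si](C)(C)C | intermediate (not isolated)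
8 | 4-methoxy-3,5-bis(methoxymethoxy)-2-(trimethylsilyl)phenyl trifluoromethanesulfonate | COCOc1cc(OS(=O)(=O)C(F)(F)F)c([Si](C)(C)C)c(OCOC)c1OC | intermediate
9 | 2-(2,3,4-trimethoxyphenyl)acetic acid | COc1ccc(CC(=O)O)c(OC)c1OC | starting material
10 | methyl 2-(2,3,4-trimethoxyphenyl)acetate | COC(=O)Cc1ccc(OC)c(OC)c1OC | intermediate
11 | sodium enolate of methyl 3-oxo-2-(2,3,4-trimethoxyphenyl)propanoate (geometry not fixed) | [Na+].[O-]C=C(C(=O)OC)c1ccc(OC)c(OC)c1OC | intermediate (not isolated)
12 | methyl (E)-3-methoxy-2-(2,3,4-trimethoxyphenyl)acrylate | CO/C=C(\c1ccc(OC)c(OC)c1OC)C(=O)OC | intermediate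
13 | (E)-3-methoxy-2-(2,3,4-trimethoxyphenyl)acrylic acid | CO/C=C(\c1ccc(OC)c(OC)c1OC)C(=O)O | intermediate
14 | 4-methoxy-3,5-bis(methoxymethoxy)benzyne (1,2-didehydrobenzene) | COCOC1=CC#CC(OCOC)=C1OC | intermediate (not isolated)
15 | cesium 4-methoxy-3,5-bis(methoxymethoxy)-2-[(E)-3-methoxy-2-(2,3,4-trimethoxyphenyl)acryloyl]phenolate | [Cs+].[O-]c1cc(OCOC)c(OC)c(OCOC)c1C(=O)/C(=C/OC)c1ccc(OC)c(OC)c1OC | intermediate (not isolated)
16 | 6-methoxy-5,7-bis(methoxymethoxy)-3-(2,3,4-trimethoxyphenyl)-4H-chromen-4-one | COCOc1cc2occ(-c3ccc(OC)c(OC)c3OC)c(=O)c2c(OCOC)c1OC | intermediate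
17 | 5,7-dihydroxy-6-methoxy-3-(2,3,4-trimethoxyphenyl)-4H-chromen-4-one | COc1ccc(-c2coc3cc(O)c(OC)c(O)c3c2=O)c(OC)c1OC | target

## Step count and risk

Total steps: 9. Longest linear sequence: 6 (steps 1, 2, 3, 4, 8, 9 from 1); the acid branch (steps 5, 6, 7) joins at step 8.

**Step 8 (key step, proposed new method).** The aryl carbanion may be protonated before acyl transfer, which would stop the sequence at the aryl ester. Acyl transfer onto the electron-rich vinylogous carbonate carbonyl may also be slow at a carbanion flanked by an acetal ether, and conjugate capture at the β-carbon may compete. The fallback uses known chemistry only: it sets out from 8 and the purchased acid 9 and comes back at 16. Fluoride-induced insertion of aryne 14 into the C–O bond of the simple arylacetic acid 9 (CsF, THF, 125 °C) should give the deoxybenzoin 1-[2-hydroxy-5-methoxy-4,6-bis(methoxymethoxy)phenyl]-2-(2,3,4-trimethoxyphenyl)ethan-1-one F1, with the same aryne regiocontrol. Heating F1 with N,N-dimethylformamide dimethyl acetal in toluene at 100 °C (enaminone formation and ring closure with loss of dimethylamine) should then give 16.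

**Step 2.** Control by sterics may be eroded by coordination of iridium to an acetal oxygen, and the very electron-rich phenol may be over-oxidised during the boronate oxidation. The fallback sets out from 2 and comes back at aryne 14 in step 8 through an isomeric precursor. Acetal-directed ortho-lithiation of 2 (n-BuLi, TMEDA), borylation with B(OMe)3 and oxidation should give 3-methoxy-2,4-bis(methoxymethoxy)phenol F2. Isopropyl isocyanate should convert it into 3-methoxy-2,4-bis(methoxymethoxy)phenyl N-isopropylcarbamate F3. Carbamate-directed ortho-lithiation and TMSCl should give 3-methoxy-2,4-bis(methoxymethoxy)-6-(trimethylsilyl)phenyl N-isopropylcarbamate F4. Carbamate cleavage (DBU, Et2NH) and triflation with PhNTf2 should give 3-methoxy-2,4-bis(methoxymethoxy)-6-(trimethylsilyl)phenyl trifluoromethanesulfonate F5, which has silyl and triflate exchanged relative to 8 and yields the same aryne 14 with CsF.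

**Step 3.** The second, equally activated ortho position may also be brominated, or the para-methoxyphenol may be oxidised to a quinone by the bromine source. The fallback avoids halogenation and also replaces step 4: it sets out from 4 and comes back at 8. Isopropyl isocyanate should give 4-methoxy-3,5-bis(methoxymethoxy)phenyl N-isopropylcarbamate F6. Directed ortho-lithiation (TMSOTf, TMEDA, then n-BuLi) at the position activated by both carbamate and acetal, with TMSCl quench, should give 4-methoxy-3,5-bis(methoxymethoxy)-2-(trimethylsilyl)phenyl N-isopropylcarbamate F7. Cleavage with DBU and Et2NH followed by PhNTf2 should give 8.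

**Step 7.** Hydroxide may add to the β-carbon and trigger deformylation (retro-Claisen) to the arylacetate, or the enol ether may hydrolyse on acidification. The fallback unmasks the acid without hydroxide: it sets out from 9 and comes back at 13. Esterification of 9 with Boc2O, DMAP and t-BuOH should give tert-butyl 2-(2,3,4-trimethoxyphenyl)acetate F8. Formylation and O-methylation as in step 6 should give tert-butyl (E)-3-methoxy-2-(2,3,4-trimethoxyphenyl)acrylate F9. Anhydrous acidolysis (TFA, CH2Cl2, 0 °C) should release 13.

## Further compounds

F1 | step 8 | 1-[2-hydroxy-5-methoxy-4,6-bis(methoxymethoxy)phenyl]-2-(2,3,4-trimethoxyphenyl)ethan-1-one | COCOc1cc(O)c(C(=O)Cc2ccc(OC)c(OC)c2OC)c(OCOC)c1OC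
F2 | step 2 | 3-methoxy-2,4-bis(methoxymethoxy)phenol | COCOc1ccc(O)c(OCOC)c1OC
F3 | step 2 | 3-methoxy-2,4-bis(methoxymethoxy)phenyl N-isopropylcarbamate | COCOc1ccc(OC(=O)NC(C)C)c(OCOC)c1OC
F4 | step 2 | 3-methoxy-2,4-bis(methoxymethoxy)-6-(trimethylsilyl)phenyl N-isopropylcarbamate | COCOc1cc([Si](C)(C)C)c(OC(=O)NC(C)C)c(OCOC)c1OC
F5 | step 2 | 3-methoxy-2,4-bis(methoxymethoxy)-6-(trimethylsilyl)phenyl trifluoromethanesulfonate | COCOc1cc([Si](C)(C)C)c(OS(=O)(=O)C(F)(F)F)c(OCOC)c1OC
F6 | step 3 | 4-methoxy-3,5-bis(methoxymethoxy)phenyl N-isopropylcarbamate | COCOc1cc(OC(=O)NC(C)C)cc(OCOC)c1OC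
F7 | step 3 | 4-methoxy-3,5-bis(methoxymethoxy)-2-(trimethylsilyl)phenyl N-isopropylcarbamate | COCOc1cc(OC(=O)NC(C)C)c([Si](C)(C)C)c(OCOC)c1OC
F8 | step 7 | tert-butyl 2-(2,3,4-trimethoxyphenyl)acetate | CC(C)(C)OC(=O)Cc1ccc(OC)c(OC)c1OC
F9 | step 7 | tert-butyl (E)-3-methoxy-2-(2,3,4-trimethoxyphenyl)acrylate | CO/C=C(\c1ccc(OC)c(OC)c1OC)C(=O)OC(C)(C)C
A1 | alternative 1 | 2-methoxybenzene-1,3,5-triol | COc1c(O)cc(O)cc1O
A2 | alternative 1 | 1-(2,4,6-trihydroxy-3-methoxyphenyl)-2-(2,3,4-trimethoxyphenyl)ethan-1-one | COc1c(O)cc(O)c(C(=O)Cc2ccc(OC)c(OC)c2OC)c1O
A3 | alternative 1 | 5,7-dihydroxy-8-methoxy-3-(2,3,4-trimethoxyphenyl)-4H-chromen-4-one | COc1ccc(-c2coc3c(OC)c(O)cc(O)c3c2=O)c(OC)c1OC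
A4 | alternative 2 | 1-[2-hydroxy-5-methoxy-4,6-bis(methoxymethoxy)phenyl]ethan-1-one | COCOc1cc(O)c(C(C)=O)c(OCOC)c1OC
A5 | alternative 2 | 3-iodo-6-methoxy-5,7-bis(methoxymethoxy)-4H-chromen-4-one | COCOc1cc2occ(I)c(=O)c2c(OCOC)c1OC
A6 | alternative 2 | (2,3,4-trimethoxyphenyl)boronic acid | COc1ccc(B(O)O)c(OC)c1OC
A7 | alternative 3 | 2,3,4-trimethoxybenzaldehyde | COc1ccc(C=O)c(OC)c1OC
A8 | alternative 3 | (E)-1-[2-hydroxy-5-methoxy-4,6-bis(methoxymethoxy)phenyl]-3-(2,3,4-trimethoxyphenyl)prop-2-en-1-one | COCOc1cc(O)c(C(=O)/C=C/c2ccc(OC)c(OC)c2OC)c(OCOC)c1OC
A9 | alternative 3 | 1-[2-hydroxy-5-methoxy-4,6-bis(methoxymethoxy)phenyl]-3,3-dimethoxy-2-(2,3,4-trimethoxyphenyl)propan-1-one (racemic) | COCOc1cc(O)c(C(=O)C(C(OC)OC)c2ccc(OC)c(OC)c2OC)c(OCOC)c1OC
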